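**Retrosynthetic overview**
1. Target ⇐ phenol desilylation ⇐ late threefold Mitsunobu esterification (inversion at C-6) of cyclobutane triacid **41** with three equivalents of bicyclic amino alcohol **11**.
2. Triacid **41** ⇐ cyclobutanone **33**: the ketone carbon is homologated to CH–CO2H (methylenation, hydroboration, oxidation with epimerisation) and CH2OSi is oxidised to CO2H.
3. Cyclobutanone **33** (cyclobutane ring) ⇐ keteniminium–alkene [2+2] of chiral aryl acetamide **21** with (E,E)-dienoate **30**, which already carries the complete side chain.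
4. **21** ⇐ catechol (O-methylation, bromination, silylation, Pd α-arylation of an acetamide); **30** ⇐ bromoacetal + methyl but-2-ynoate (syn-carbocupration), then Wittig, reduction, silylation.
5. **11** ⇐ Pauson–Khand reaction of enyne **6**, which closes the piperidine and cyclopentenone rings in one step; the methyl stereocentre comes from a Cu-catalysed allylic alkylation.

**Assumption:** the sense of induction of the ferrocenyl diphosphine (step 3) and of the (2S,5S)-pyrrolidine amide (step 18) is taken to be the one needed; if either is opposite, the mirror-image ligand or amine is used with no other change.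

**Abbreviations:** Ar = 3-methoxy-4-[tri(propan-2-yl)silyloxy]phenyl; TBS = tert-butyl(dimethyl)silyl; TIPS = tri(propan-2-yl)silyl. Cyclobutane locants used in names: C-1 = quaternary (methyl-bearing) carbon, C-2 = aryl-bearing carbon, C-3 = carbon opposite C-1, C-4 = side-chain-bearing carbon.

---

### Fragment 1: amino alcohol 11

**Step 1**
Reactants: 1 but-2-yn-1-amine
Product: 2 methyl but-2-yn-1-ylcarbamate
Conditions: ClCO2Me, Et3N, CH2Cl2, 0 °C → rt
Reagents that add atoms: methyl chloroformate COC(=O)Cl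
Why: N-acylation of the primary amine gives a carbamate that activates N–H for alkylation and is a latent N-methyl group.

**Step 2**
Reactants: 2 methyl but-2-yn-1-ylcarbamate; 3 (2E)-1,4-dibromobut-2-ene
Product: 5 methyl [(2E)-4-bromobut-2-en-1-yl](but-2-yn-1-yl)carbamate, via sodium carbamate salt 4 (not isolated)
Conditions: NaH, DMF, 0 °C; then 3 (4 equiv), 0 °C → rt
Reagents that add atoms: none
Why: SN2 N-alkylation of the carbamate anion, with excess dibromide suppressing double substitution.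

**Step 3**
Reactants: 5 methyl [(2E)-4-bromobut-2-en-1-yl](but-2-yn-1-yl)carbamate
Product: 6 methyl (but-2-yn-1-yl)[(2R)-2-methylbut-3-en-1-yl]carbamate
Conditions: MeMgBr, CuBr·SMe2 (5 mol%), (S,S)-Taniaphos, Fe(C5H5)[C5H3(PPh2)CH(NMe2)C6H4PPh2] (6 mol%), CH2Cl2, −75 °C
Reagents that add atoms: methylmagnesium bromide C[Mg]Br
Why: copper-catalysed asymmetric allylic alkylation (SN2′) delivers methyl to the γ-carbon under control of the chiral diphosphine, setting the (R)-methyl stereocentre (later C-4) and leaving the terminal alkene.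

**Step 4**
Reactants: 6 methyl (but-2-yn-1-yl)[(2R)-2-methylbut-3-en-1-yl]carbamate
Product: 7 methyl (4R,4aR)-4,7-dimethyl-6-oxo-1,3,4,4a,5,6-hexahydro-2H-cyclopenta[c]pyridine-2-carboxylate
Conditions: Co2(CO)8 (10 mol%), tetramethylthiourea (60 mol%), CO (1 atm), benzene, 70 °C
Reagents that add atoms: carbon monoxide [C-]#[O+]
Why: intramolecular Pauson–Khand [2+2+1] closes both rings, and the allylic methyl sits pseudo-equatorial in the chair-like insertion transition state so that H-4a ends cis to the C-4 methyl.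

**Step 5**
Reactants: 7 methyl (4R,4aR)-4,7-dimethyl-6-oxo-1,3,4,4a,5,6-hexahydro-2H-cyclopenta[c]pyridine-2-carboxylate
Product: 9 methyl (4R,4aR,7R,7aS)-4,7-dimethyl-6-oxooctahydro-2H-cyclopenta[c]pyridine-2-carboxylate, via 7-epi ketone 8 (not isolated)
Conditions: H2 (4 atm), Pd/C, EtOAc, rt; filter; then NaOMe (0.2 equiv), MeOH, rt
Reagents that add atoms: none
Why: catalytic hydrogenation adds H2 to the enone from the face of H-4a (cis ring fusion at C-7a), and base epimerisation α to the ketone then moves the C-7 methyl to the convex face, trans to C-1, the thermodynamic position.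

**Step 6**
Reactants: 9 methyl (4R,4aR,7R,7aS)-4,7-dimethyl-6-oxooctahydro-2H-cyclopenta[c]pyridine-2-carboxylate
Product: 10 methyl (4R,4aR,6S,7R,7aS)-6-hydroxy-4,7-dimethyloctahydro-2H-cyclopenta[c]pyridine-2-carboxylate
Conditions: LiBH(s-Bu)3, THF, −78 °C; H2O
Reagents that add atoms: none
Why: the bulky hydride attacks the cyclopentanone anti to the adjacent C-7 methyl (as in 2-methylcyclopentanone reductions), giving the alcohol with OH cis to that methyl (6S).

**Step 7**
Reactants: 10 methyl (4R,4aR,6S,7R,7aS)-6-hydroxy-4,7-dimethyloctahydro-2H-cyclopenta[c]pyridine-2-carboxylate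
Product: 11 (4R,4aR,6S,7R,7aS)-2,4,7-trimethyloctahydro-1H-cyclopenta[c]pyridin-6-ol
Conditions: LiAlH4, THF, reflux; H2O, aq. NaOH
Reagents that add atoms: none
Why: hydride reduction of the methyl carbamate to N–CH3 leaves all stereocentres untouched and gives the C-6 epimer of the amino alcohol in the target.

### Fragment 2: aryl acetamide 21

**Step 8**
Reactants: 12 benzene-1,2-diol
Product: 13 2-methoxyphenol
Conditions: MeI (1.0 equiv), K2CO3, acetone, reflux
Reagents that add atoms: iodomethane CI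
Why: Williamson mono-O-methylation, with the dimethyl ether and unreacted diol removed by base extraction and distillation.

**Step 9**
Reactants: 13 2-methoxyphenol
Product: 14 4-bromo-2-methoxyphenol
Conditions: NBS, MeCN, 0 °C
Reagents that add atoms: N-bromosuccinimide O=C1CCC(=O)N1Br
Why: electrophilic aromatic bromination goes para to the free hydroxyl, the stronger director.

**Step 10**
Reactants: 14 4-bromo-2-methoxyphenol
Product: 15 (4-bromo-2-methoxyphenoxy)tri(propan-2-yl)silane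
Conditions: TIPSCl, imidazole, DMF, rt
Reagents that add atoms: chlorotri(propan-2-yl)silane CC(C)[Si](Cl)(C(C)C)C(C)C
Why: O-silylation gives a phenol ether stable to base, Lewis acid and oxidants and removable by fluoride at the end.

**Step 11**
Reactants: 16 (2S,5S)-2,5-dimethylpyrrolidine; 17 acetyl chloride
Product: 18 1-[(2S,5S)-2,5-dimethylpyrrolidin-1-yl]ethan-1-one
Conditions: Et3N, CH2Cl2, 0 °C
Reagents that add atoms: none
Why: N-acylation attaches the C2-symmetric amine that later controls the facial sense of the keteniminium cycloaddition.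

**Step 12**
Reactants: 18 1-[(2S,5S)-2,5-dimethylpyrrolidin-1-yl]ethan-1-one; 15 (4-bromo-2-methoxyphenoxy)tri(propan-2-yl)silane
Product: 21 1-[(2S,5S)-2,5-dimethylpyrrolidin-1-yl]-2-Ar-ethan-1-one, via lithium enolate 19 (not isolated), via chlorozinc enolate 20 (not isolated)
Conditions: s-BuLi, THF, −78 °C; ZnCl2, → rt; then 15, Pd(dba)2 (2 mol%), P(t-Bu)3 (2 mol%), THF, rt → 50 °C
Reagents that add atoms: none
Why: palladium-catalysed α-arylation of the amide zinc enolate (Negishi-type) couples the aryl bromide cleanly, and the mild zinc enolate avoids diarylation.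

### Fragment 3: dienoate 30

**Step 13**
Reactants: 22 2-(2-bromoethyl)-1,3-dioxolane; 23 methyl but-2-ynoate
Product: 26 methyl (2E)-5-(1,3-dioxolan-2-yl)-3-methylpent-2-enoate, via Grignard reagent 24 (not isolated), via organocopper reagent 25 (not isolated)
Conditions: Mg, THF, 30 °C; CuBr·SMe2 (1.0 equiv), −78 °C; then 23, −78 °C; aq. NH4Cl
Reagents that add atoms: none
Why: syn-carbocupration of the ynoate and protonation of the alkenylcopper with retention place the new chain trans to CO2Me, fixing the (E)-trisubstituted enoate of the side chain.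

**Step 14**
Reactants: 26 methyl (2E)-5-(1,3-dioxolan-2-yl)-3-methylpent-2-enoate
Product: 27 methyl (2E)-3-methyl-6-oxohex-2-enoate
Conditions: 1 M HCl, acetone, rt
Reagents that add atoms: water O
Why: acid-catalysed acetal hydrolysis frees the aldehyde without touching the enoate.

**Step 15**
Reactants: 27 methyl (2E)-3-methyl-6-oxohex-2-enoate
Product: 28 methyl (2E,6E)-3,7-dimethyl-8-oxoocta-2,6-dienoate
Conditions: Ph3P=C(CH3)CHO, toluene, 90 °C
Reagents that add atoms: 2-(triphenyl-λ5-phosphanylidene)propanal CC(C=O)=P(c1ccccc1)(c1ccccc1)c1ccccc1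
Why: Wittig olefination with a stabilised ylide gives the (E)-2-methyl enal (chain trans to CHO).

**Step 16**
Reactants: 28 methyl (2E,6E)-3,7-dimethyl-8-oxoocta-2,6-dienoate
Product: 29 methyl (2E,6E)-8-hydroxy-3,7-dimethylocta-2,6-dienoate
Conditions: NaBH4, CeCl3·7H2O, MeOH, 0 °C
Reagents that add atoms: none
Why: Luche 1,2-reduction converts the enal to the allylic alcohol and leaves the enoate alone.

**Step 17**
Reactants: 29 methyl (2E,6E)-8-hydroxy-3,7-dimethylocta-2,6-dienoate
Product: 30 methyl (2E,6E)-8-(TBS-oxy)-3,7-dimethylocta-2,6-dienoate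
Conditions: TBSCl, imidazole, CH2Cl2, rt
Reagents that add atoms: tert-butyl(chloro)dimethylsilane CC(C)(C)[Si](C)(C)Cl
Why: silylation masks the alcohol (the future ring carboxyl) and makes CH2OSi the bulkier group on the electron-rich alkene.

### Cyclobutane core and end game

**Step 18**
Reactants: 21 1-[(2S,5S)-2,5-dimethylpyrrolidin-1-yl]-2-Ar-ethan-1-one; 30 methyl (2E,6E)-8-(TBS-oxy)-3,7-dimethylocta-2,6-dienoate
Product: 33 methyl (2E)-5-[(1R,2S,4R)-2-Ar-1-(TBS-oxymethyl)-1-methyl-3-oxocyclobutan-4-yl]-3-methylpent-2-enoate, via keteniminium triflate 31 (not isolated), via cyclobutaniminium triflate 32 (not isolated)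
Conditions: Tf2O, 2,4,6-collidine, ClCH2CH2Cl, −20 °C → rt; then 30 (1.5 equiv), 70 °C; aq. NaHCO3, rt; Et3N (cat.), CH2Cl2
Reagents that add atoms: water O
Why: keteniminium–alkene [2+2] cycloaddition (Ghosez type), in which the iminium carbon bonds to the less substituted alkene carbon and the aryl-bearing carbon closes on the tertiary centre; the (E)-alkene puts the side chain cis to methyl, the C2-symmetric amine sets the absolute sense, and the α-aryl centre equilibrates so that aryl, side chain and CH2OSi are all pseudo-equatorial (aryl cis to methyl).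

**Step 19**
Reactants: 33 methyl (2E)-5-[(1R,2S,4R)-2-Ar-1-(TBS-oxymethyl)-1-methyl-3-oxocyclobutan-4-yl]-3-methylpent-2-enoate
Product: 34 methyl (2E)-5-[(1R,2S,4S)-2-Ar-1-(TBS-oxymethyl)-1-methyl-3-methylidenecyclobutan-4-yl]-3-methylpent-2-enoate
Conditions: Zn, CH2Br2, TiCl4, THF/CH2Cl2, 0 °C → rt
Reagents that add atoms: dibromomethane BrCBr
Why: Takai–Lombardo methylenation is non-basic, so the hindered, enolisable ketone is converted without epimerising the α-centres or touching the esters.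

**Step 20**
Reactants: 34 methyl (2E)-5-[(1R,2S,4S)-2-Ar-1-(TBS-oxymethyl)-1-methyl-3-methylidenecyclobutan-4-yl]-3-methylpent-2-enoate
Product: 36 methyl (2E)-5-[(1R,2S,3R,4S)-2-Ar-1-(TBS-oxymethyl)-3-(hydroxymethyl)-1-methylcyclobutan-4-yl]-3-methylpent-2-enoate, via B-alkyl-9-borabicyclononane 35 (not isolated)
Conditions: 9-BBN, THF, rt → 50 °C; then H2O2, aq. NaOAc, 0 °C
Reagents that add atoms: hydrogen peroxide OO
Why: anti-Markovnikov hydroboration–oxidation of the only reactive alkene delivers H to the ring carbon from the face away from aryl and side chain (CH2OH cis to both), a centre that is corrected in step 22.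

**Step 21**
Reactants: 36 methyl (2E)-5-[(1R,2S,3R,4S)-2-Ar-1-(TBS-oxymethyl)-3-(hydroxymethyl)-1-methylcyclobutan-4-yl]-3-methylpent-2-enoate
Product: 37 methyl (2E)-5-[(1R,2S,3R,4S)-2-Ar-1,3-bis(hydroxymethyl)-1-methylcyclobutan-4-yl]-3-methylpent-2-enoate
Conditions: CSA (cat.), MeOH, 0 °C → rt
Reagents that add atoms: none
Why: acid-catalysed methanolysis removes the primary alkyl TBS ether while the aryl TIPS ether survives.

**Step 22**
Reactants: 37 methyl (2E)-5-[(1R,2S,3R,4S)-2-Ar-1,3-bis(hydroxymethyl)-1-methylcyclobutan-4-yl]-3-methylpent-2-enoate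
Product: 39 methyl (2E)-5-[(1R,2S,3S,4S)-2-Ar-1,3-diformyl-1-methylcyclobutan-4-yl]-3-methylpent-2-enoate, via cis-dialdehyde 38 (not isolated)
Conditions: Dess–Martin periodinane, NaHCO3, CH2Cl2, rt; then DBU (0.3 equiv), CH2Cl2, rt
Reagents that add atoms: none
Why: Dess–Martin oxidation of both primary alcohols followed by base epimerisation of the only enolisable formyl-bearing carbon moves that CHO trans to both aryl and side chain, the thermodynamic arrangement with methyl as the only pseudo-axial group.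

**Step 23**
Reactants: 39 methyl (2E)-5-[(1R,2S,3S,4S)-2-Ar-1,3-diformyl-1-methylcyclobutan-4-yl]-3-methylpent-2-enoate
Product: 40 (1R,2S,3S,4S)-2-Ar-4-[(3E)-5-methoxy-3-methyl-5-oxopent-3-en-1-yl]-1-methylcyclobutane-1,3-dicarboxylic acid
Conditions: NaClO2, NaH2PO4, 2-methylbut-2-ene, t-BuOH/H2O, rt
Reagents that add atoms: sodium chlorite [Na+].[O-]Cl=O
Why: Pinnick oxidation converts both aldehydes to acids without epimerisation, and the scavenger protects the electron-rich arene and the enoate.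

**Step 24**
Reactants: 40 (1R,2S,3S,4S)-2-Ar-4-[(3E)-5-methoxy-3-methyl-5-oxopent-3-en-1-yl]-1-methylcyclobutane-1,3-dicarboxylic acid
Product: 41 (1R,2S,3S,4S)-2-Ar-4-[(3E)-4-carboxy-3-methylbut-3-en-1-yl]-1-methylcyclobutane-1,3-dicarboxylic acid
Conditions: Me3SnOH, ClCH2CH2Cl, 80 °C; dilute aq. HCl
Reagents that add atoms: trimethyltin hydroxide C[Sn](C)(C)O
Why: near-neutral tin hydroxide cleavage of the methyl ester keeps the aryl silyl ether and the (E)-enoate geometry intact.

**Step 25**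
Reactants: 41 (1R,2S,3S,4S)-2-Ar-4-[(3E)-4-carboxy-3-methylbut-3-en-1-yl]-1-methylcyclobutane-1,3-dicarboxylic acid; 11 (4R,4aR,6S,7R,7aS)-2,4,7-trimethyloctahydro-1H-cyclopenta[c]pyridin-6-ol (three equivalents are built into the product)
Product: 42 O-TIPS ether of the target (tris[(4R,4aR,6R,7R,7aS)-2,4,7-trimethyloctahydro-1H-cyclopenta[c]pyridin-6-yl] triester of 41)
Conditions: 11 (3.6 equiv in all), PPh3 (4 equiv), DIAD (4 equiv), THF/toluene, 0 °C → rt
Reagents that add atoms: two further equivalents of amino alcohol 11 O[C@H]1C[C@H]2[C@H](CN(C)C[C@@H]2C)[C@H]1C.O[C@H]1C[C@H]2[C@H](CN(C)C[C@@H]2C)[C@H]1C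
Why: threefold Mitsunobu esterification, in which each of the three carboxylates of 41 takes up one molecule of 11 by SN2 displacement of its activated C-6 oxygen with inversion to give the three (6R) esters, with the phenol masked so that it cannot compete.

**Step 26**
Reactants: 42 O-TIPS ether of the target
Product: 43 target CNP0251577.2
Conditions: Bu4NF, AcOH, THF, 0 °C
Reagents that add atoms: none
Why: buffered fluoride cleaves the aryl silyl ether selectively without touching the three esters, the enoate or the tertiary amines.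

---

### Compound list

1 | but-2-yn-1-amine | CC#CCN | starting material
2 | methyl but-2-yn-1-ylcarbamate | CC#CCNC(=O)OC | intermediate
3 | (2E)-1,4-dibromobut-2-ene | BrC/C=C/CBr | starting material
4 | sodium salt of carbamate 2 | CC#CC[N-]C(=O)OC.[Na+] | intermediate (not isolated)
5 | methyl [(2E)-4-bromobut-2-en-1-yl](but-2-yn-1-yl)carbamate | CC#CCN(C/C=C/CBr)C(=O)OC | intermediate
6 | methyl (but-2-yn-1-yl)[(2R)-2-methylbut-3-en-1-yl]carbamate | CC#CCN(C[C@H](C)C=C)C(=O)OC | intermediate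
7 | methyl (4R,4aR)-4,7-dimethyl-6-oxo-1,3,4,4a,5,6-hexahydro-2H-cyclopenta[c]pyridine-2-carboxylate | O=C1C[C@H]2C(CN(C(=O)OC)C[C@@H]2C)=C1C | intermediate
8 | methyl (4R,4aR,7S,7aS)-4,7-dimethyl-6-oxooctahydro-2H-cyclopenta[c]pyridine-2-carboxylate (cis-fused, 7-methyl cis to C-1) | O=C1C[C@H]2[C@H](CN(C(=O)OC)C[C@@H]2C)[C@@H]1C | intermediate (not isolated)
9 | methyl (4R,4aR,7R,7aS)-4,7-dimethyl-6-oxooctahydro-2H-cyclopenta[c]pyridine-2-carboxylate (cis-fused, 7-methyl cis to H-7a) | O=C1C[C@H]2[C@H](CN(C(=O)OC)C[C@@H]2C)[C@H]1C | intermediate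
10 | methyl (4R,4aR,6S,7R,7aS)-6-hydroxy-4,7-dimethyloctahydro-2H-cyclopenta[c]pyridine-2-carboxylate (OH cis to 7-methyl) | O[C@H]1C[C@H]2[C@H](CN(C(=O)OC)C[C@@H]2C)[C@H]1C | intermediate
11 | (4R,4aR,6S,7R,7aS)-2,4,7-trimethyloctahydro-1H-cyclopenta[c]pyridin-6-ol | O[C@H]1C[C@H]2[C@H](CN(C)C[C@@H]2C)[C@H]1C | intermediate
12 | benzene-1,2-diol | Oc1ccccc1O | starting material
13 | 2-methoxyphenol | COc1ccccc1O | intermediate
14 | 4-bromo-2-methoxyphenol | COc1cc(Br)ccc1O | intermediate
15 | (4-bromo-2-methoxyphenoxy)tri(propan-2-yl)silane | COc1cc(Br)ccc1O[Si](C(C)C)(C(C)C)C(C)C | intermediate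
16 | (2S,5S)-2,5-dimethylpyrrolidine | C[C@H]1CC[C@H](C)N1 | starting material
17 | acetyl chloride | CC(=O)Cl | starting material
18 | 1-[(2S,5S)-2,5-dimethylpyrrolidin-1-yl]ethan-1-one | CC(=O)N1[C@@H](C)CC[C@@H]1C | intermediate
19 | lithium enolate of 18 | [Li]OC(=C)N1[C@@H](C)CC[C@@H]1C | intermediate (not isolated)
20 | chlorozinc enolate of 18 (C-bound form) | Cl[Zn]CC(=O)N1[C@@H](C)CC[C@@H]1C | intermediate (not isolated)
21 | 1-[(2S,5S)-2,5-dimethylpyrrolidin-1-yl]-2-{3-methoxy-4-[tri(propan-2-yl)silyloxy]phenyl}ethan-1-one | COc1cc(CC(=O)N2[C@@H](C)CC[C@@H]2C)ccc1O[Si](C(C)C)(C(C)C)C(C)C | intermediate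
22 | 2-(2-bromoethyl)-1,3-dioxolane | BrCCC1OCCO1 | starting material
23 | methyl but-2-ynoate | CC#CC(=O)OC | starting material
24 | [2-(1,3-dioxolan-2-yl)ethyl]magnesium bromide | Br[Mg]CCC1OCCO1 | intermediate (not isolated)
25 | [2-(1,3-dioxolan-2-yl)ethyl]copper | [Cu]CCC1OCCO1 | intermediate (not isolated)
26 | methyl (2E)-5-(1,3-dioxolan-2-yl)-3-methylpent-2-enoate | COC(=O)/C=C(\C)CCC1OCCO1 | intermediate
27 | methyl (2E)-3-methyl-6-oxohex-2-enoate | COC(=O)/C=C(\C)CCC=O | intermediate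
28 | methyl (2E,6E)-3,7-dimethyl-8-oxoocta-2,6-dienoate | COC(=O)/C=C(\C)CC/C=C(\C)C=O | intermediate
29 | methyl (2E,6E)-8-hydroxy-3,7-dimethylocta-2,6-dienoate | COC(=O)/C=C(\C)CC/C=C(\C)CO | intermediate
30 | methyl (2E,6E)-8-{[tert-butyl(dimethyl)silyl]oxy}-3,7-dimethylocta-2,6-dienoate | COC(=O)/C=C(\C)CC/C=C(\C)CO[Si](C)(C)C(C)(C)C | intermediate
31 | keteniminium triflate from 21 (1-(2-Ar-ethenylidene)-(2S,5S)-2,5-dimethylpyrrolidinium triflate) | COc1cc(C=C=[N+]2[C@@H](C)CC[C@@H]2C)ccc1O[Si](C(C)C)(C(C)C)C(C)C.[O-]S(=O)(=O)C(F)(F)F | intermediate (not isolated)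
32 | cyclobutaniminium triflate (iminium of ketone 33 with the (2S,5S)-pyrrolidine) | COc1cc([C@@H]2C(=[N+]3[C@@H](C)CC[C@@H]3C)[C@H](CC/C(C)=C/C(=O)OC)[C@@]2(C)CO[Si](C)(C)C(C)(C)C)ccc1O[Si](C(C)C)(C(C)C)C(C)C.[O-]S(=O)(=O)C(F)(F)F | intermediate (not isolated)
33 | methyl (2E)-5-[(1R,2S,4R)-2-Ar-1-(TBS-oxymethyl)-1-methyl-3-oxocyclobutan-4-yl]-3-methylpent-2-enoate (aryl, side chain and methyl mutually cis) | COc1cc([C@@H]2C(=O)[C@H](CC/C(C)=C/C(=O)OC)[C@@]2(C)CO[Si](C)(C)C(C)(C)C)ccc1O[Si](C(C)C)(C(C)C)C(C)C | intermediate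
34 | methyl (2E)-5-[(1R,2S,4S)-2-Ar-1-(TBS-oxymethyl)-1-methyl-3-methylidenecyclobutan-4-yl]-3-methylpent-2-enoate | COc1cc([C@@H]2C(=C)[C@H](CC/C(C)=C/C(=O)OC)[C@@]2(C)CO[Si](C)(C)C(C)(C)C)ccc1O[Si](C(C)C)(C(C)C)C(C)C | intermediate
35 | B-alkyl-9-borabicyclo[3.3.1]nonane adduct of 34 (boron on the new exocyclic CH2, ring configuration as in 36) | COc1cc([C@@H]2[C@H](CB3C4CCCC3CCC4)[C@H](CC/C(C)=C/C(=O)OC)[C@@]2(C)CO[Si](C)(C)C(C)(C)C)ccc1O[Si](C(C)C)(C(C)C)C(C)C | intermediate (not isolated)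
36 | methyl (2E)-5-[(1R,2S,3R,4S)-2-Ar-1-(TBS-oxymethyl)-3-(hydroxymethyl)-1-methylcyclobutan-4-yl]-3-methylpent-2-enoate (CH2OH cis to aryl and side chain) | COc1cc([C@@H]2[C@H](CO)[C@H](CC/C(C)=C/C(=O)OC)[C@@]2(C)CO[Si](C)(C)C(C)(C)C)ccc1O[Si](C(C)C)(C(C)C)C(C)C | intermediate
37 | methyl (2E)-5-[(1R,2S,3R,4S)-2-Ar-1,3-bis(hydroxymethyl)-1-methylcyclobutan-4-yl]-3-methylpent-2-enoate | COc1cc([C@@H]2[C@H](CO)[C@H](CC/C(C)=C/C(=O)OC)[C@@]2(C)CO)ccc1O[Si](C(C)C)(C(C)C)C(C)C | intermediate
38 | methyl (2E)-5-[(1R,2S,3R,4S)-2-Ar-1,3-diformyl-1-methylcyclobutan-4-yl]-3-methylpent-2-enoate (3-CHO cis to aryl and side chain) | COc1cc([C@@H]2[C@H](C=O)[C@H](CC/C(C)=C/C(=O)OC)[C@@]2(C)C=O)ccc1O[Si](C(C)C)(C(C)C)C(C)C | intermediate (not isolated)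
39 | methyl (2E)-5-[(1R,2S,3S,4S)-2-Ar-1,3-diformyl-1-methylcyclobutan-4-yl]-3-methylpent-2-enoate (3-CHO trans to aryl and side chain) | COc1cc([C@@H]2[C@@H](C=O)[C@H](CC/C(C)=C/C(=O)OC)[C@@]2(C)C=O)ccc1O[Si](C(C)C)(C(C)C)C(C)C | intermediate
40 | (1R,2S,3S,4S)-2-Ar-4-[(3E)-5-methoxy-3-methyl-5-oxopent-3-en-1-yl]-1-methylcyclobutane-1,3-dicarboxylic acid | COc1cc([C@@H]2[C@@H](C(=O)O)[C@H](CC/C(C)=C/C(=O)OC)[C@@]2(C)C(=O)O)ccc1O[Si](C(C)C)(C(C)C)C(C)C | intermediate
41 | (1R,2S,3S,4S)-2-Ar-4-[(3E)-4-carboxy-3-methylbut-3-en-1-yl]-1-methylcyclobutane-1,3-dicarboxylic acid | COc1cc([C@@H]2[C@@H](C(=O)O)[C@H](CC/C(C)=C/C(=O)O)[C@@]2(C)C(=O)O)ccc1O[Si](C(C)C)(C(C)C)C(C)C | intermediate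
42 | O-TIPS ether of the target: tris[(4R,4aR,6R,7R,7aS)-2,4,7-trimethyloctahydro-1H-cyclopenta[c]pyridin-6-yl] triester of 41 | COc1cc([C@@H]2[C@@H](C(=O)O[C@@H]3C[C@H]4[C@H](CN(C)C[C@@H]4C)[C@H]3C)[C@H](CC/C(C)=C/C(=O)O[C@@H]3C[C@H]4[C@H](CN(C)C[C@@H]4C)[C@H]3C)[C@@]2(C)C(=O)O[C@@H]2C[C@H]3[C@H](CN(C)C[C@@H]3C)[C@H]2C)ccc1O[Si](C(C)C)(C(C)C)C(C)C | intermediate
43 | CNP0251577.2: tris[(4R,4aR,6R,7R,7aS)-2,4,7-trimethyloctahydro-1H-cyclopenta[c]pyridin-6-yl] triester of (1R,2S,3S,4S)-4-[(3E)-4-carboxy-3-methylbut-3-en-1-yl]-2-(4-hydroxy-3-methoxyphenyl)-1-methylcyclobutane-1,3-dicarboxylic acid | COc1cc([C@@H]2[C@@H](C(=O)O[C@@H]3C[C@H]4[C@H](CN(C)C[C@@H]4C)[C@H]3C)[C@H](CC/C(C)=C/C(=O)O[C@@H]3C[C@H]4[C@H](CN(C)C[C@@H]4C)[C@H]3C)[C@@]2(C)C(=O)O[C@@H]2C[C@H]3[C@H](CN(C)C[C@@H]3C)[C@H]2C)ccc1O | target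

---

**Total step count:** 26.
**Longest linear sequence:** 14 steps (steps 13–17, then 18–26).

**Three steps most likely to fail**

**Step 18 (keteniminium [2+2]).** The electron-rich aryl keteniminium may undergo Friedel–Crafts side reactions, and regiochemistry and auxiliary control are unproven on this trisubstituted alkene. The fallback sets out from 18 and 30 and returns at 33, and it introduces the aryl group after the ring is made. Acetamide 18 is activated (Tf2O, 2,4,6-collidine) to the parent keteniminium triflate F1, which adds to 30 to give the cyclobutaniminium triflate F2. Hydrolysis gives the aryl-free cyclobutanone F3. A palladium-catalysed ketone α-arylation of F3 with bromide 15 (Pd(dba)2, P(t-Bu)3, K3PO4, toluene, 80 °C) at its only α-methylene then installs the aryl group, and the basic medium equilibrates the new centre to the all-pseudo-equatorial isomer 33.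

**Step 19 (methylenation of the hindered, enolisable cyclobutanone).** The ketone is flanked by two substituted α-carbons and may react sluggishly. The fallback sets out from 33 and returns at 39, replacing methylenation/hydroboration by a one-carbon homologation through an enol ether. Wittig reaction of 33 with the ylide made in the flask from (methoxymethyl)triphenylphosphonium chloride and KOt-Bu gives the methoxymethylidene cyclobutane F4. Aqueous HCl in THF hydrolyses the enol ether and the TBS ether together to the hydroxy aldehyde F5. Dess–Martin oxidation of the remaining alcohol and DBU equilibration, as in step 22, then give 39.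

**Step 25 (threefold Mitsunobu).** Three SN2 displacements at a hindered secondary carbon, one by a neopentyl-type carboxylate, may stall or give elimination. The fallback sets out from 11 and 41 and returns at 42, changing from alcohol activation to acid activation. Alcohol 11 is first inverted by Mitsunobu reaction with 4-nitrobenzoic acid to the (6R) 4-nitrobenzoate F6, and K2CO3 in MeOH then frees the (6R) amino alcohol F7. Triacid 41 is converted with oxalyl chloride (cat. DMF) into the tris(acid chloride) F8. Acylation of F7 (3.5 equiv) with F8 (Et3N, DMAP, CH2Cl2) proceeds with retention at C-6 and gives 42.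

---

### Further compounds

F1 | step 18 | 1-ethenylidene-(2S,5S)-2,5-dimethylpyrrolidinium triflate | C=C=[N+]1[C@@H](C)CC[C@@H]1C.[O-]S(=O)(=O)C(F)(F)F
F2 | step 18 | cyclobutaniminium triflate of F3 with the (2S,5S)-pyrrolidine | C1C(=[N+]2[C@@H](C)CC[C@@H]2C)[C@H](CC/C(C)=C/C(=O)OC)[C@@]1(C)CO[Si](C)(C)C(C)(C)C.[O-]S(=O)(=O)C(F)(F)F
F3 | step 18 | methyl (2E)-5-[(1R,2S)-2-(TBS-oxymethyl)-2-methyl-4-oxocyclobutyl]-3-methylpent-2-enoate | C1C(=O)[C@H](CC/C(C)=C/C(=O)OC)[C@@]1(C)CO[Si](C)(C)C(C)(C)C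
F4 | step 19 | methyl (2E)-5-[2-Ar-1-(TBS-oxymethyl)-3-(methoxymethylidene)-1-methylcyclobutan-4-yl]-3-methylpent-2-enoate (ring configuration as in 33, enol ether E/Z mixture) | COc1cc([C@@H]2C(=COC)[C@H](CC/C(C)=C/C(=O)OC)[C@@]2(C)CO[Si](C)(C)C(C)(C)C)ccc1O[Si](C(C)C)(C(C)C)C(C)C
F5 | step 19 | methyl (2E)-5-[2-Ar-3-formyl-1-(hydroxymethyl)-1-methylcyclobutan-4-yl]-3-methylpent-2-enoate (epimer mixture at C-3, other centres as in 33) | COc1cc([C@@H]2C(C=O)[C@H](CC/C(C)=C/C(=O)OC)[C@@]2(C)CO)ccc1O[Si](C(C)C)(C(C)C)C(C)C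
F6 | step 25 | (4R,4aR,6R,7R,7aS)-2,4,7-trimethyloctahydro-1H-cyclopenta[c]pyridin-6-yl 4-nitrobenzoate | O=C(O[C@@H]1C[C@H]2[C@H](CN(C)C[C@@H]2C)[C@H]1C)c1ccc(cc1)[N+](=O)[O-]
F7 | step 25 | (4R,4aR,6R,7R,7aS)-2,4,7-trimethyloctahydro-1H-cyclopenta[c]pyridin-6-ol | O[C@@H]1C[C@H]2[C@H](CN(C)C[C@@H]2C)[C@H]1C
F8 | step 25 | (1R,2S,3S,4S)-2-Ar-4-[(3E)-5-chloro-3-methyl-5-oxopent-3-en-1-yl]-1-methylcyclobutane-1,3-dicarbonyl dichloride | COc1cc([C@@H]2[C@@H](C(=O)Cl)[C@H](CC/C(C)=C/C(=O)Cl)[C@@]2(C)C(=O)Cl)ccc1O[Si](C(C)C)(C(C)C)C(C)C
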